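## Analysis of the target

Compound 21 is 6-ethyl-4-hydroxy-3-{[(2R)-4,6-dihydroxy-5-(2-methylpropanoyl)-2-(prop-1-en-2-yl)-2,3-dihydro-1-benzofuran-7-yl]methyl}-5-methyl-2H-pyran-2-one. It has three parts: a fully substituted phloroglucinol ring (ring A, C3a to C7a), a dihydrofuran fused to it (ring B: O1, C2, C3), and a 4-hydroxy-2-pyrone (ring C) joined to C7 through one methylene carbon. Ring A carries three oxygens (O1, C4–OH, C6–OH) and three different carbon substituents (C3 at C3a, the isobutyryl group at C5, the methylene at C7), so each position of phloroglucinol has to be addressed in a fixed order. The only stereocenter is C2 (R), an allylic, aryloxy-bearing carbon with the isopropenyl group. Nothing else in the molecule can relay stereochemistry to it, so it must be set by a reagent or catalyst. The sensitive sites are: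
- the C2–O1 allyl aryl ether, which can ionize under acid or be reopened by zerovalent palladium;
- the 1,1-disubstituted alkene, which adds protic acids;
- the free acylphloroglucinol, an easily oxidized carbon nucleophile;
- the pyrone, a vinylogous acid and lactone;
- the methylene bridge, which can exchange partners under forcing conditions.

The difficulty is the combination of regiochemical ordering on ring A, one isolated stereocenter, and the union of two different enol-type nucleophiles through one carbon without symmetric dimers. The strategy rests on one feature: C3, C2 and the isopropenyl group are the five carbons of one isoprene unit, and ring B is attached to ring A only through C3a–C3 and O1–C2. These are the two bonds that an arylpalladium and a neighbouring phenoxide can add across one double bond of a 1,3-diene.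

## Retrosynthetic reasoning

**Methylene bridge.** The last bonds made are C7–CH2 and CH2–C3' of 21. Cutting both gives the acylphloroglucinol 12, the pyrone 17 and the one-carbon iminium salt 18. C7 is the only unsubstituted carbon of ring A in 12 and C3 is the only nucleophilic carbon of 17, so neither partner needs protection. The bridge and the pyrone are also the most fragile parts of 21 and should see no further chemistry. The forward reaction must give the mixed product and not the two symmetric ones. For that reason 17 is first converted into its Mannich base 19, and the acceptor 20 is released from it only once 12 is present.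

**Phenol protection.** 12 is traced back to its bis-MOM ether 11. The MOM groups leave exactly one free hydroxyl for ring closure, direct the lithiation that places the acyl group, and tolerate base and palladium. They are removed with dilute acid, the only step in which the finished stereocenter meets a proton source.

**Ring B (key disconnection).** Ring B of 11 is removed by cutting C3a–C3 and O1–C2. This takes away the ring, the isopropenyl group and the stereocenter together and leads to the achiral iodophenol 9 and isoprene 10. Cutting C2–C3 or the C2–isopropenyl bond instead would leave the stereocenter for a separate operation and would require the alkene to be made later by elimination. In the forward direction a zerovalent palladium catalyst with a chiral phosphine must add the aryl group of 9 to the vinyl terminus of 10 and let the phenoxide close on the internal allyl carbon with facial control.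

**Spectator groups on 9.** The isobutyryl group is already present in 9 by design. A 2-iodophenol with a para acyl group is a substrate type well suited to this annulation, the acyl group makes the phenol more acidic, and no organolithium step follows the creation of C2. Acylation after annulation would require a lithiation to choose between C5 and C7, both of which lie between two oxygens.

**Carbon–iodine bond.** 9 comes from the phenol 8. In 8 the two positions ortho to the hydroxyl are equivalent and the para position carries the ketone, so mono-iodination can give only 9. Iodination at the stage of 3 would have had to discriminate between an ortho position and the para position between the two MOM ethers.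

**Aryl–acyl bond.** 8 comes from the silyl ether 7, and 7 from the arene 4 and the anhydride 5 by cutting the aryl–carbonyl bond. The forward step is a lithiation of 4 between the two MOM ethers to give 6, followed by acylation. The third oxygen is masked as a triisopropylsilyl ether, which does not direct lithiation and shields both neighbouring positions, so 6 is the only aryllithium that can form. Fluoride then frees the one hydroxyl that becomes O1.

**MOM ethers.** 4 comes from the phenol 3, and 3 from phloroglucinol 1 and chloromethyl methyl ether 2. The three hydroxyls of 1 are equivalent, so only the degree of alkylation has to be controlled. That is a matter of stoichiometry and separation, not of regiochemistry.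

**Pyrone.** 17 is opened at its lactone C2–O1 bond to the diketo ester 16. 16 is cut at C4–C5 into the keto ester 13 and the amide 14. The forward steps are a γ-acylation of the dianion 15 and an enol lactonization.

## Alternatives that were turned down

**Alternative 1: acylketene annulation with ring switch.**
- Disconnection: ring C is cut at C3'–C4' and O1'–C2'. The bridge C7–CH2–C3' is kept inside a dihydrocoumarin, used as its silyl ketene acetal A4 (5,7-bis[(tert-butyldimethylsilyl)oxy]-2-[(trimethylsilyl)oxy]-4H-chromene).
- Forward key step: the dioxinone A2 (6-ethyl-2,2,5-trimethyl-4H-1,3-dioxin-4-one) is heated to release the acylketene A3 (2-methyl-3-oxopent-1-en-1-one). A3 bonds to C3' of A4 through its ketene carbon and to C2' through its ketone oxygen, and the aryloxide is expelled. The product is A1 (3-{[2,4-bis(tert-butyldimethylsilyloxy)-6-hydroxyphenyl]methyl}-6-ethyl-4-hydroxy-5-methyl-2H-pyran-2-one).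
- For: the bridging carbon belongs to one reactant from the start, so no symmetric dimers can form. On this point it is stronger than step 10 of the chosen route. The pyrone is built and attached in one operation.
- Against: A1 has no isobutyryl group, no ring B and no stereocenter. All three would have to be added to a molecule that already carries the acidic pyrone. The C5 acylation would have to go between two silyl ethers without a directing group that tolerates an organolithium. Ring B would still need an asymmetric annulation on the liberated phenol, whose iodination would again have to choose between an ortho and a para position. The ketene addition to a hindered, endocyclic ketene acetal must also run at thermolysis temperature in the presence of three silyl groups.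
- Comparison: the sequence after the key step is longer and the stereocenter is set late, next to the fragile pyrone. The chosen strategy spends its key step on ring B and C2 and accepts a selectivity risk only in the last bond formation.

**Alternative 2: benzannulation to build ring A.**
- Disconnection: ring A is taken apart at C7a–C3a, C4–C5 and C7a–C7 into the cyclobutenone A6 (methyl 3-(2-ethoxy-4-oxocyclobut-2-en-1-yl)propanoate) and the ynol ether A7 (1-ethoxy-5-methylhex-4-en-1-yne).
- Forward key step: heating opens A6 electrocyclically, the resulting ketene adds A7 in a [2+2] manner, and a second ring opening, 6π closure and tautomerization give the phenol A5 (methyl 3-[2,4-diethoxy-6-hydroxy-5-(3-methylbut-2-en-1-yl)phenyl]propanoate).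
- For: every substituent of ring A appears in a fixed place: the free hydroxyl that becomes O1, the prenyl group on C3a, the propanoate on C7 and two ether oxygens. This does not depend on symmetry or directing effects, so in regiochemical certainty it is at least equal to the chosen route.
- Against: ring A is the one part of 21 that can be bought as 1, and building it requires two sensitive, multistep partners. Ring B would have to come from the prenyl group by asymmetric epoxidation, cyclization and dehydration of a tertiary alcohol. The key step therefore does not address the stereocenter, and the alkene needs a late elimination of uncertain regiochemistry. C5 is still unacylated, the pyrone must be grown from the ester, and ethyl ethers need strong Lewis acids for cleavage next to the allylic aryl ether.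
- Comparison: the step count is far higher. The chosen route gets the same regiochemical security from the symmetry of 1 and one blocking group, and obtains the alkene directly from 10.

**Alternative 3: [2+2+2] cyclotrimerization closing rings A and B.**
- Disconnection: rings A and B are cut at C7a–C3a, C4–C5 and C6–C7. This gives the oxygen-tethered diyne A9 (tert-butyl{[(3R)-6-ethoxy-3-(ethynyloxy)-2-methylhex-5-yn-2-yl]oxy}dimethylsilane), which already holds C2, and the ynone A10 (1-ethoxy-4-methylpent-1-yn-3-one).
- Forward key step: a monovalent rhodium phosphine catalyst joins the two alkynes of A9 with A10 to give A8 (1-[(2R)-2-{2-[(tert-butyldimethylsilyl)oxy]propan-2-yl}-4,6-diethoxy-2,3-dihydro-1-benzofuran-5-yl]-2-methylpropan-1-one).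
- For: both rings and the C5 acyl group are formed at once, and the stereocenter comes from a precursor of secure configuration that the key step does not touch. On placement of the acyl group and certainty of configuration it is stronger than the chosen route.
- Against: A9 contains an ethynyl ether of a secondary alcohol with β-hydrogens, a group prone to thermal fragmentation, and a second ynol ether. Its enantioselective preparation is long. The orientation of A10 during insertion is not enforced. A8 carries the tertiary silyl ether, so desilylation and a regioselective dehydration must follow, and the ethyl ethers raise the same cleavage problem as in alternative 2.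
- Comparison: there are more steps both before and after the key step. The chosen route uses catalytic asymmetric induction on an achiral iodophenol, takes the alkene unchanged from 10, and removes its protecting groups with dilute acid.

Key step: step 6

Remark: the sense of induction of the chiral ligand is not predicted here. The ligand antipode that gives the 2R product is assumed, both antipodes being accessible from the two enantiomers of tert-butanesulfinamide.

## Route

Step 1
Reactants: 1 phloroglucinol (benzene-1,3,5-triol); 2 chloromethyl methyl ether
Product: 3 3,5-bis(methoxymethoxy)phenol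
Conditions: 2 (2.1 equiv), i-Pr2NEt (2.5 equiv), CH2Cl2–DMF, 0 °C to rt; chromatography
Reagents that add atoms: none
Why: O-alkylation of phenols with an α-chloro ether (MOM ether formation); the three hydroxyls are equivalent, so the product distribution depends only on stoichiometry, and the mono-, bis- and tris-ethers differ enough in polarity to be separated, the mono-ether being resubmitted.

Step 2
Reactants: 3 3,5-bis(methoxymethoxy)phenol
Product: 4 [3,5-bis(methoxymethoxy)phenoxy]tri(propan-2-yl)silane
Conditions: i-Pr3SiCl (1.2 equiv), imidazole, DMF, rt
Reagents that add atoms: chlorotri(propan-2-yl)silane, CC(C)[Si](Cl)(C(C)C)C(C)C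
Why: Imidazole-promoted silylation of a phenol; the bulky silyl ether is stable to alkyllithiums, does not direct metalation and shields both positions next to it.

Step 3
Reactants: 4 [3,5-bis(methoxymethoxy)phenoxy]tri(propan-2-yl)silane; 5 2-methylpropanoic anhydride (isobutyric anhydride)
Product: 7 1-[2,6-bis(methoxymethoxy)-4-{[tri(propan-2-yl)silyl]oxy}phenyl]-2-methylpropan-1-one, via [2,6-bis(methoxymethoxy)-4-{[tri(propan-2-yl)silyl]oxy}phenyl]lithium 6 (not isolated)
Conditions: n-BuLi (1.1 equiv), THF, 0 °C, 1 h; then cannulated into 5 (3 equiv), THF, −78 °C to 0 °C
Reagents that add atoms: none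
Why: Directed ortho-metalation at the only carbon flanked by two MOM ethers, then acylation of the aryllithium by inverse addition to excess anhydride; the ketone formed is shielded on both sides and α-branched, which should hold back a second addition.

Step 4
Reactants: 7 1-[2,6-bis(methoxymethoxy)-4-{[tri(propan-2-yl)silyl]oxy}phenyl]-2-methylpropan-1-one
Product: 8 1-[4-hydroxy-2,6-bis(methoxymethoxy)phenyl]-2-methylpropan-1-one
Conditions: Bu4NF (1.1 equiv), THF, 0 °C; aq. NH4Cl
Reagents that add atoms: none
Why: Fluoride cleavage of an aryl silyl ether, made easy here by the para ketone, which stabilizes the departing phenoxide; MOM ethers and the ketone are inert to fluoride.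

Step 5
Reactants: 8 1-[4-hydroxy-2,6-bis(methoxymethoxy)phenyl]-2-methylpropan-1-one
Product: 9 1-[4-hydroxy-3-iodo-2,6-bis(methoxymethoxy)phenyl]-2-methylpropan-1-one
Conditions: I2 (1.0 equiv), NaHCO3, THF–H2O, 0 °C
Reagents that add atoms: iodine, II
Why: Electrophilic aromatic iodination of a phenoxide; the two ortho positions are equivalent and the para position is blocked by the acyl group, so only one mono-iodide can form, the bicarbonate buffer protects the MOM ethers and one equivalent of iodine limits di-iodination.

Step 6
Reactants: 9 1-[4-hydroxy-3-iodo-2,6-bis(methoxymethoxy)phenyl]-2-methylpropan-1-one; 10 isoprene (2-methylbuta-1,3-diene)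
Product: 11 1-[(2R)-4,6-bis(methoxymethoxy)-2-(prop-1-en-2-yl)-2,3-dihydro-1-benzofuran-5-yl]-2-methylpropan-1-one
Conditions: Pd2(dba)3·CHCl3 (5 mol %), chiral N-methyl sulfinamide monophosphine of the TY-Phos type (20 mol %), PhONa (2 equiv), 10 (5 equiv), toluene, 50 °C, sealed tube
Reagents that add atoms: none
Why: Zerovalent palladium formed from Pd2(dba)3 and the phosphine inserts into the C–I bond of the phenoxide of 9, and the divalent arylpalladium adds across the less substituted double bond of 10 with the aryl group on the terminal CH2, which forms C3a–C3 and leaves palladium on an allyl unit spanning C2, the methyl-bearing carbon and the far CH2. The neighbouring phenoxide attacks the proximal allyl terminus, which forms O1–C2, closes ring B in a 5-exo mode (attack at the distal CH2 would be a 7-endo closure) and returns zerovalent palladium. The closest known reaction type is the Larock heteroannulation of 2-halophenols with 1,3-dienes in its enantioselective Heck/Tsuji–Trost form with chiral sulfinamide phosphines, for which 2-halophenols with a para acyl group and isoprene are competent partners. C2 is set by the ligand: the two diastereomeric π-allyl complexes can interconvert through the σ-allyl form at the unsubstituted CH2 terminus, and the chiral pocket decides which of them undergoes C–O bond formation, so the ligand antipode is chosen for 2R. Regioselectivity for the vinyl CH2 over the isopropenyl CH2 follows from the lower substitution of that alkene, and the choice of oxygen is fixed because 9 has a single free hydroxyl beside the iodine. β-Hydride elimination to an aryl diene should be held back once the allyl is η3-bound with the phenoxide next to it. The MOM ethers and the twisted, enolizable aryl ketone are inert to the weak base and the catalyst.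

Step 7
Reactants: 11 1-[(2R)-4,6-bis(methoxymethoxy)-2-(prop-1-en-2-yl)-2,3-dihydro-1-benzofuran-5-yl]-2-methylpropan-1-one
Product: 12 1-[(2R)-4,6-dihydroxy-2-(prop-1-en-2-yl)-2,3-dihydro-1-benzofuran-5-yl]-2-methylpropan-1-one
Conditions: HCl (1 M in MeOH, from AcCl), MeOH–THF, 0 °C to rt
Reagents that add atoms: none
Why: Acid-catalysed transacetalization of the MOM ethers to dimethoxymethane; both ethers flank the ketone and each phenol formed is stabilized by a hydrogen bond to the carbonyl, so dilute acid at or below room temperature should suffice and leave the isopropenyl group and the C2–O1 bond, and with it the configuration at C2, untouched.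

Step 8
Reactants: 13 methyl 3-oxopentanoate; 14 N-methoxy-N-methylpropanamide
Product: 16 methyl 4-methyl-3,5-dioxoheptanoate, via dilithium dienolate 15 (not isolated)
Conditions: LiN(i-Pr)2 (2.2 equiv), THF, −78 to 0 °C; then 14, −78 to 0 °C; aq. HCl
Reagents that add atoms: none
Why: γ-Acylation of a β-keto ester dianion with a Weinreb amide; the dianion reacts at its more basic terminal carbon, and the chelated tetrahedral adduct survives until work-up, which prevents over-addition and proton transfer to unreacted dianion.

Step 9
Reactants: 16 methyl 4-methyl-3,5-dioxoheptanoate
Product: 17 6-ethyl-4-hydroxy-5-methyl-2H-pyran-2-one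
Conditions: DBU (1.5 equiv), toluene, reflux; aq. HCl
Reagents that add atoms: none
Why: Base-mediated enol lactonization of a 3,5-dioxo ester; the enolate oxygen of the C5 ketone attacks the ester, methanol is lost and the ring tautomerizes to the 4-hydroxy-2-pyrone.

Step 10
Reactants: 12 1-[(2R)-4,6-dihydroxy-2-(prop-1-en-2-yl)-2,3-dihydro-1-benzofuran-5-yl]-2-methylpropan-1-one; 17 6-ethyl-4-hydroxy-5-methyl-2H-pyran-2-one; 18 N,N-dimethylmethaniminium iodide (Eschenmoser's salt)
Product: 21 6-ethyl-4-hydroxy-3-{[(2R)-4,6-dihydroxy-5-(2-methylpropanoyl)-2-(prop-1-en-2-yl)-2,3-dihydro-1-benzofuran-7-yl]methyl}-5-methyl-2H-pyran-2-one, via Mannich base 19 (not isolated), via methylidene pyrandione 20 (not isolated)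
Conditions: 17 (1.2 equiv), 18 (1.2 equiv), NaOAc (1.2 equiv), MeCN, rt; then 12 (1.0 equiv), 70 °C
Reagents that add atoms: none
Why: Mannich aminomethylation of the pyrone at C3, E1cB loss of the amine from the zwitterionic Mannich base to the methylidene dione, and Friedel–Crafts-type Michael addition of C7 of 12, its only unsubstituted ring carbon; consuming 17 as its Mannich base before 12 is added should suppress pyrone–pyrone coupling, and the weakly basic, non-ionizing conditions leave C2 unaffected.

## Compound list

1 | phloroglucinol (benzene-1,3,5-triol) | Oc1cc(O)cc(O)c1 | starting material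
2 | chloromethyl methyl ether | COCCl | starting material
3 | 3,5-bis(methoxymethoxy)phenol | COCOc1cc(O)cc(OCOC)c1 | intermediate
4 | [3,5-bis(methoxymethoxy)phenoxy]tri(propan-2-yl)silane | COCOc1cc(OCOC)cc(O[Si](C(C)C)(C(C)C)C(C)C)c1 | intermediate
5 | 2-methylpropanoic anhydride (isobutyric anhydride) | CC(C)C(=O)OC(=O)C(C)C | starting material
6 | [2,6-bis(methoxymethoxy)-4-{[tri(propan-2-yl)silyl]oxy}phenyl]lithium | [Li]c1c(OCOC)cc(O[Si](C(C)C)(C(C)C)C(C)C)cc1OCOC | intermediate (not isolated)
7 | 1-[2,6-bis(methoxymethoxy)-4-{[tri(propan-2-yl)silyl]oxy}phenyl]-2-methylpropan-1-one | CC(C)C(=O)c1c(OCOC)cc(O[Si](C(C)C)(C(C)C)C(C)C)cc1OCOC | intermediate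
8 | 1-[4-hydroxy-2,6-bis(methoxymethoxy)phenyl]-2-methylpropan-1-one | CC(C)C(=O)c1c(OCOC)cc(O)cc1OCOC | intermediate
9 | 1-[4-hydroxy-3-iodo-2,6-bis(methoxymethoxy)phenyl]-2-methylpropan-1-one | CC(C)C(=O)c1c(OCOC)cc(O)c(I)c1OCOC | intermediate
10 | isoprene (2-methylbuta-1,3-diene) | C=CC(C)=C | starting material
11 | 1-[(2R)-4,6-bis(methoxymethoxy)-2-(prop-1-en-2-yl)-2,3-dihydro-1-benzofuran-5-yl]-2-methylpropan-1-one | C=C(C)[C@H]1Cc2c(OCOC)c(C(=O)C(C)C)c(OCOC)cc2O1 | intermediate
12 | 1-[(2R)-4,6-dihydroxy-2-(prop-1-en-2-yl)-2,3-dihydro-1-benzofuran-5-yl]-2-methylpropan-1-one | C=C(C)[C@H]1Cc2c(O)c(C(=O)C(C)C)c(O)cc2O1 | intermediate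
13 | methyl 3-oxopentanoate | CCC(=O)CC(=O)OC | starting material
14 | N-methoxy-N-methylpropanamide | CCC(=O)N(C)OC | starting material
15 | dilithium 1-methoxypenta-1,3-diene-1,3-bis(olate) | CC=C([O-])C=C([O-])OC.[Li+].[Li+] | intermediate (not isolated)
16 | methyl 4-methyl-3,5-dioxoheptanoate | CCC(=O)C(C)C(=O)CC(=O)OC | intermediate
17 | 6-ethyl-4-hydroxy-5-methyl-2H-pyran-2-one | CCc1oc(=O)cc(O)c1C | intermediate
18 | N,N-dimethylmethaniminium iodide (Eschenmoser's salt) | C=[N+](C)C.[I-] | starting material
19 | 3-[(dimethylamino)methyl]-6-ethyl-4-hydroxy-5-methyl-2H-pyran-2-one | CCc1oc(=O)c(CN(C)C)c(O)c1C | intermediate (not isolated)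
20 | 6-ethyl-5-methyl-3-methylidene-2H-pyran-2,4(3H)-dione | CCC1=C(C)C(=O)C(=C)C(=O)O1 | intermediate (not isolated)
21 | 6-ethyl-4-hydroxy-3-{[(2R)-4,6-dihydroxy-5-(2-methylpropanoyl)-2-(prop-1-en-2-yl)-2,3-dihydro-1-benzofuran-7-yl]methyl}-5-methyl-2H-pyran-2-one | C=C(C)[C@H]1Cc2c(O)c(C(=O)C(C)C)c(O)c(Cc3c(O)c(C)c(CC)oc3=O)c2O1 | target

## Step count and least certain steps

Total step count: 10. Longest linear sequence: 8 steps (steps 1 to 7 and step 10). Steps 8 and 9 are the pyrone branch, which joins at step 10.

**Step 6 (key step).** The most likely failure is poor facial discrimination together with slow turnover. The arylpalladium is flanked by the phenoxide on one side and a MOM ether on the other, which is more crowded than the simple halophenols such ligands are tuned for. Insertion of 10 then competes with protodeiodination. Re-ionization of the allylic aryl ether of 11 by zerovalent palladium could also erode enantiomeric purity over time. Fallback: from 9 and 10, a ligand-free annulation with Pd(OAc)2, NaHCO3 and Bu4NCl in DMF at 80 °C should give racemic 1-[4,6-bis(methoxymethoxy)-2-(prop-1-en-2-yl)-2,3-dihydro-1-benzofuran-5-yl]-2-methylpropan-1-one F1. F1 is resolved by preparative chromatography on a chiral stationary phase. The unwanted antipode, 1-[(2S)-4,6-bis(methoxymethoxy)-2-(prop-1-en-2-yl)-2,3-dihydro-1-benzofuran-5-yl]-2-methylpropan-1-one F2, is set aside, and the 2R antipode is 11, where the route resumes.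

**Step 10.** The most likely failure is scrambling to symmetric dimers. Retro-Mannich exchange can return free 17, which then adds to 20, and the acceptor 20 can be consumed by self-condensation before 12 intercepts it. Fallback: the roles are exchanged. From 12, aminomethylation of C7 with 18 and NaOAc gives 1-[(2R)-7-[(dimethylamino)methyl]-4,6-dihydroxy-2-(prop-1-en-2-yl)-2,3-dihydro-1-benzofuran-5-yl]-2-methylpropan-1-one F3. Heating F3 with 17 in dioxane should release an ortho-quinone methide on ring A that is trapped by C3 of the pyrone, arriving at 21.

**Step 7.** The most likely failure is acid attack on the isopropenyl unit: Markovnikov addition of methanol or chloride to the alkene, or ionization of the allylic C2–O1 bond with ring opening and loss of configuration. Fallback: from 11, the MOM ethers are exchanged under buffered, non-protic conditions with TMSOTf and 2,2'-bipyridyl in CH2Cl2 at 0 °C. This gives 1-[(2R)-2-(prop-1-en-2-yl)-4,6-bis(trimethylsilyloxy)-2,3-dihydro-1-benzofuran-5-yl]-2-methylpropan-1-one F4, which water hydrolyses to 12.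

**Step 3.** The most likely failure is proton transfer from the α-position of the anhydride to the aryllithium, which returns 4, or a second addition to the ketone. Fallback: from 4, the aryllithium 6 is generated as before and added to isobutyraldehyde. The resulting racemic carbinol 1-[2,6-bis(methoxymethoxy)-4-{[tri(propan-2-yl)silyl]oxy}phenyl]-2-methylpropan-1-ol F5 is oxidized with Dess–Martin periodinane to 7.

**Step 1.** The most likely failure is an unfavourable statistical distribution of mono-, bis- and tris-ethers, with some C-alkylation of the electron-rich ring. Fallback: the acyl group is introduced first and used to differentiate the hydroxyls. From 1, Friedel–Crafts acylation with isobutyryl chloride and AlCl3 gives 2-methyl-1-(2,4,6-trihydroxyphenyl)propan-1-one F6. The hydroxyl para to the ketone, the most acidic and least hindered one, is silylated with i-Pr3SiCl and imidazole to give 1-[2,6-dihydroxy-4-{[tri(propan-2-yl)silyl]oxy}phenyl]-2-methylpropan-1-one F7. The two remaining hydroxyls are converted into MOM ethers with 2 and NaH in DMF. This sequence returns at 7 and replaces steps 1 to 3.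

## Further compounds

F1 | step 6 | rac-1-[4,6-bis(methoxymethoxy)-2-(prop-1-en-2-yl)-2,3-dihydro-1-benzofuran-5-yl]-2-methylpropan-1-one | C=C(C)C1Cc2c(OCOC)c(C(=O)C(C)C)c(OCOC)cc2O1
F2 | step 6 | 1-[(2S)-4,6-bis(methoxymethoxy)-2-(prop-1-en-2-yl)-2,3-dihydro-1-benzofuran-5-yl]-2-methylpropan-1-one | C=C(C)[C@@H]1Cc2c(OCOC)c(C(=O)C(C)C)c(OCOC)cc2O1
F3 | step 10 | 1-[(2R)-7-[(dimethylamino)methyl]-4,6-dihydroxy-2-(prop-1-en-2-yl)-2,3-dihydro-1-benzofuran-5-yl]-2-methylpropan-1-one | C=C(C)[C@H]1Cc2c(O)c(C(=O)C(C)C)c(O)c(CN(C)C)c2O1
F4 | step 7 | 1-[(2R)-2-(prop-1-en-2-yl)-4,6-bis(trimethylsilyloxy)-2,3-dihydro-1-benzofuran-5-yl]-2-methylpropan-1-one | C=C(C)[C@H]1Cc2c(O[Si](C)(C)C)c(C(=O)C(C)C)c(O[Si](C)(C)C)cc2O1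
F5 | step 3 | 1-[2,6-bis(methoxymethoxy)-4-{[tri(propan-2-yl)silyl]oxy}phenyl]-2-methylpropan-1-ol (racemic) | CC(C)C(O)c1c(OCOC)cc(O[Si](C(C)C)(C(C)C)C(C)C)cc1OCOC
F6 | step 1 | 2-methyl-1-(2,4,6-trihydroxyphenyl)propan-1-one | CC(C)C(=O)c1c(O)cc(O)cc1O
F7 | step 1 | 1-[2,6-dihydroxy-4-{[tri(propan-2-yl)silyl]oxy}phenyl]-2-methylpropan-1-one | CC(C)C(=O)c1c(O)cc(O[Si](C(C)C)(C(C)C)C(C)C)cc1O
A1 | alternative 1 | 3-{[2,4-bis(tert-butyldimethylsilyloxy)-6-hydroxyphenyl]methyl}-6-ethyl-4-hydroxy-5-methyl-2H-pyran-2-one | CCc1oc(=O)c(Cc2c(O)cc(O[Si](C)(C)C(C)(C)C)cc2O[Si](C)(C)C(C)(C)C)c(O)c1C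
A2 | alternative 1 | 6-ethyl-2,2,5-trimethyl-4H-1,3-dioxin-4-one | CCC1=C(C)C(=O)OC(C)(C)O1
A3 | alternative 1 | 2-methyl-3-oxopent-1-en-1-one | CCC(=O)C(C)=C=O
A4 | alternative 1 | 5,7-bis[(tert-butyldimethylsilyl)oxy]-2-[(trimethylsilyl)oxy]-4H-chromene | C[Si](C)(C)OC1=CCc2c(O[Si](C)(C)C(C)(C)C)cc(O[Si](C)(C)C(C)(C)C)cc2O1
A5 | alternative 2 | methyl 3-[2,4-diethoxy-6-hydroxy-5-(3-methylbut-2-en-1-yl)phenyl]propanoate | COC(=O)CCc1c(O)c(CC=C(C)C)c(OCC)cc1OCC
A6 | alternative 2 | methyl 3-(2-ethoxy-4-oxocyclobut-2-en-1-yl)propanoate | CCOC1=CC(=O)C1CCC(=O)OC
A7 | alternative 2 | 1-ethoxy-5-methylhex-4-en-1-yne | CCOC#CCC=C(C)C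
A8 | alternative 3 | 1-[(2R)-2-{2-[(tert-butyldimethylsilyl)oxy]propan-2-yl}-4,6-diethoxy-2,3-dihydro-1-benzofuran-5-yl]-2-methylpropan-1-one | CC(C)(O[Si](C)(C)C(C)(C)C)[C@H]1Cc2c(OCC)c(C(=O)C(C)C)c(OCC)cc2O1
A9 | alternative 3 | tert-butyl{[(3R)-6-ethoxy-3-(ethynyloxy)-2-methylhex-5-yn-2-yl]oxy}dimethylsilane | CC(C)(O[Si](C)(C)C(C)(C)C)[C@H](OC#C)CC#COCC
A10 | alternative 3 | 1-ethoxy-4-methylpent-1-yn-3-one | CCOC#CC(=O)C(C)C
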